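Time is your choice here: the delta flask is running, and you must decide whether to stop it at 50 min or leave it on.

common to all: gas phase 1.9 mM (held)
- delta: starting material 26 mM; the very flask that is asked about, followed so far
- gamma: starting material 39 mM; run made earlier
- flask: starting material 26 mM; time 50 min

- delta (time / min: target / %, crystals / %): 0.333: 0.6, 0.7; 0.667: 0.8, 0; 1.00: 1.2, 0.8; 2.00: 3.7, 0; 4.00: 6.5, 0
- gamma (time / min: target / %, crystals / %): 2.00: 2.3, 0.3; 5.00: 8.5, 0.3; 10.0: 16.0, 0; 15.0: 21.4, 0.3; 20.0: 26.8, 2.4

(readings scatter by 0.3 percentage points)

- how much target and crystals together there is at 50 min, in percent of the starting material charged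
- concentration of dissolved gas in solution at 50 min, in percent of saturation

- for target the crystals are counted in
- as a solid, counted per litre of solution: crystals
- at the start none of the gas phase is in solution

Step 1. Read the target column as it stands, since the crystals are already counted in it. The delta flask shows 6.5% at 4.00 min and gamma shows 8.5% at 5.00 min, close per minute. Both have the gas held at 1.9 mM, so I use gamma's percent curve for delta.

Step 2. Gamma's curve bends. It gains 16.0% in its first 10.0 min and 11 percentage points in the next 10.0 min, which is less. I treat this as a pseudo-first-order decay. The natural log of first gain over second gain, divided by the stretch, reads 0.0393 min⁻¹. This is a reading, with 0.3 points of scatter on each value.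

Step 3. Join the two ends. The ceiling, the percent of target the curve is heading for, is the first gain divided by the part of the decay finished in that stretch: 49.2%.

Step 4. My reckoning at 50 min is 42.3%. The ceiling lies 6.9 points above that, so my plan is to stop there.

Step 5. The forecast says 58% (51% to 75%), on the ground that “the reaction is first order in starting material”, and it puts c(dissolved gas) at 93% of saturation (75% to 99%). My figure for target is lower, and I make no figure of my own for c(dissolved gas).

Step 6. The delta flask gives 43.9% at 50 min, with c(dissolved gas) at 68.4% of saturation.

2 dissolved gas → self-condensation product (k = 440 L mol⁻¹ min⁻¹); gas phase ⇌ dissolved gas, rate k2*(csat - [dissolved gas]) (kL = 2.60 min⁻¹); crystals ⇌ target, rate k3*(cs3 - [target]) while solid is left; crystals form when [target] > cs3 (solubility = 9.40 mM, k = 12.0 min⁻¹); starting material + dissolved gas → target (k = 16.0 L mol⁻¹ min⁻¹); starting material → side product (k = 0.0190 min⁻¹) Side product stands beside the target at 42.0%. The 43.9% is 89.2% of the ceiling of 49.2%. For the same flask read at 2.0 h, the ceiling and 0.0393 min⁻¹ give 48.8%, and that neighbour flask holds 50.8%.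

The data are calculated with made-up constants; noise was put on by code.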